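**Retrosynthetic overview**
- The target is an isomer of a linear C20 enynyl acetate; the cyclopentenone (the only ring) is formed last by closing C8–C12, the bond made in the allene oxide / oxidopentadienyl-cation cyclization of the eicosanoid pathway.
- Forward sense of that step: propargylic acetate → acyloxyallene (allene-oxide surrogate) → 4π conrotatory closure onto the activated C12 ketone → acetyl shift from O9 to O12.
- C12 (R) and the 7Z alkene are copied from the allene axis, which is copied from the C7 acetate centre (lipase resolution).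
- C9–C10 is made by Sonogashira coupling of a C1–C9 propargylic acetate with a C10–C20 β,β-dichlorovinyl ketone.
- C1–C9 piece: cross-metathesis, then ethynyl addition. C10–C20 piece: Weinreb amide of (Z)-non-3-enoic acid plus 2,2-dichlorovinyllithium.

Assumption: chain compounds carry prostanoid numbering (C1 = ester carbon, C20 = terminal methyl), and the chirality transfer in step 8 follows the model stated there (C7–H turns inward, C12–O turns outward).

**Route**

Step 1
Reactants: 1 methyl hex-5-enoate; 2 (E)-but-2-enal (crotonaldehyde)
Product: 3 methyl (E)-7-oxohept-5-enoate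
Conditions: second-generation Hoveyda–Grubbs catalyst RuCl2(H2IMes)(=CH-C6H4-2-OiPr) (2 mol%), 2 (5 equiv), CH2Cl2, 40 °C
Reagents that add atoms: none
Why: Olefin cross-metathesis of a terminal alkene with an enal is selective for the cross product and gives the E-enal under thermodynamic control.

Step 2
Reactants: 3 methyl (E)-7-oxohept-5-enoate; 4 ethynylmagnesium bromide
Product: 6 methyl (E)-7-acetoxynon-5-en-8-ynoate (racemic), via bromomagnesium alkoxide 5 (not isolated)
Conditions: 4 (1.05 equiv), THF, −78 °C; then Ac2O (2 equiv), DMAP (5 mol%), −78 → 0 °C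
Reagents that add atoms: acetic anhydride CC(=O)OC(C)=O
Why: Grignard 1,2-addition to the aldehyde (far faster than to the methyl ester at −78 °C) followed by O-acylation of the magnesium alkoxide in the same flask; C7 is racemic here and is resolved in step 3.

Step 3
Reactants: 6 methyl (E)-7-acetoxynon-5-en-8-ynoate (racemic)
Product: 7 methyl (5E,7R)-7-acetoxynon-5-en-8-ynoate
Conditions: immobilized Candida antarctica lipase B, MeOH (3 equiv), MTBE, 30 °C, stopped at about 55% conversion; chromatography
Reagents that add atoms: none
Why: Lipase kinetic resolution by enantioselective methanolysis; by the Kazlauskas model (ethynyl small, alkenyl chain large) the (7S)-acetate is cleaved fast and the (7R)-acetate is left in high ee, while methanolysis of the C1 methyl ester is degenerate.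

Step 4
Reactants: 8 (Z)-non-3-en-1-ol
Product: 9 (Z)-non-3-enoic acid
Conditions: CrO3, H2SO4, acetone/H2O, 0 °C
Reagents that add atoms: water O
Why: Jones oxidation of the primary alcohol through the aldehyde hydrate; the isolated Z alkene is not touched at 0 °C.

Step 5
Reactants: 9 (Z)-non-3-enoic acid
Product: 11 (Z)-N-methoxy-N-methylnon-3-enamide, via acyl imidazole 10 (not isolated)
Conditions: 1,1'-carbonyldiimidazole (1.1 equiv), CH2Cl2, 0 °C → rt; then MeNHOMe·HCl (1.3 equiv), rt
Reagents that add atoms: N,O-dimethylhydroxylamine hydrochloride CNOC.Cl; 1,1'-carbonyldiimidazole O=C(n1ccnc1)n1ccnc1 (its imidazolyl group is found in 10 only)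
Why: Weinreb amide formation through the acyl imidazole, under conditions mild enough to leave the β,γ-alkene out of conjugation.

Step 6
Reactants: 11 (Z)-N-methoxy-N-methylnon-3-enamide; 12 1,1-dichloroethene
Product: 14 (Z)-1,1-dichloroundeca-1,5-dien-3-one, via 2,2-dichlorovinyllithium 13 (not isolated)
Conditions: 12 (1.5 equiv), n-BuLi (1.4 equiv), THF/Et2O/pentane 4:1:1, −110 °C; then 11, −110 → −90 °C; AcOH quench at −90 °C
Reagents that add atoms: none
Why: Weinreb ketone synthesis with a vinyllithium carbenoid; the chelated tetrahedral adduct stops at the ketone, and the cold acidic quench keeps the β,γ-enone unconjugated.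

Step 7
Reactants: 7 methyl (5E,7R)-7-acetoxynon-5-en-8-ynoate; 14 (Z)-1,1-dichloroundeca-1,5-dien-3-one
Product: 15 methyl (5E,7R,10Z,14Z)-7-acetoxy-10-chloro-12-oxoicosa-5,10,14-trien-8-ynoate
Conditions: PdCl2(PPh3)2 (3 mol%), CuI (6 mol%), iPr2NEt (1.5 equiv), 14 (1.5 equiv), THF, 0 °C → rt
Reagents that add atoms: none
Why: Sonogashira coupling of a vinylogous acyl chloride; as with other 1,1-dichloroalkenes, zerovalent palladium should insert first into the less hindered C–Cl bond trans to the acyl group, which puts the alkyne trans to the ketone (10Z) and keeps the ketone oxygen away from the alkyne in the silver stage of step 8.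

Step 8
Reactants: 15 methyl (5E,7R,10Z,14Z)-7-acetoxy-10-chloro-12-oxoicosa-5,10,14-trien-8-ynoate
Product: 18 methyl (5E,7Z,12R,14Z)-12-acetoxy-10-chloro-9-oxoprosta-5,7,10,14-tetraenoate, via allenyl acetate 16 (not isolated), via U-shaped allenyl acetate 17 (not isolated)
Conditions: AgSbF6 (5 mol%), CH2Cl2, 0 °C; then SnCl4 (0.5 equiv), −78 → −20 °C; aq NaHCO3
Reagents that add atoms: none
Why: Proposed new method: a silver-catalysed suprafacial [3,3] acyloxy shift (propargyl ester to allenyl ester rearrangement) turns the (7R) centre into the (aR) allene axis of 16, SnCl4 then equilibrates the C10=C11 bond by reversible chloride addition at C10 and binds the C12 ketone of the U-shaped isomer 17 to give a 1-oxy-4-acyloxypentadienyl cation that closes C8–C12 by 4π conrotatory electrocyclization (closest known types: the ring-closing event of the Piancatelli rearrangement, the allenyl-ether Nazarov cyclization and the allene oxide to cyclopentenone closure of oxylipin biosynthesis), with the C7 hydrogen turning inward and the tin-bound oxygen outward so that the axis is copied into the 7Z alkene and the 12R centre, and the resulting O-acetyl oxocarbenium ion passes its acetyl group to the tin alkoxide on C12 (1,5-acyl shift) to release the C9 ketone, making the step a net isomerization.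

**Compound list**

1 | methyl hex-5-enoate | C=CCCCC(=O)OC | starting material
2 | (E)-but-2-enal (crotonaldehyde) | C/C=C/C=O | starting material
3 | methyl (E)-7-oxohept-5-enoate | O=C/C=C/CCCC(=O)OC | intermediate
4 | ethynylmagnesium bromide | C#C[Mg]Br | starting material
5 | bromomagnesium alkoxide of methyl (E)-7-hydroxynon-5-en-8-ynoate (racemic) | C#CC(O[Mg]Br)/C=C/CCCC(=O)OC | intermediate
6 | methyl (E)-7-acetoxynon-5-en-8-ynoate (racemic) | C#CC(OC(C)=O)/C=C/CCCC(=O)OC | intermediate
7 | methyl (5E,7R)-7-acetoxynon-5-en-8-ynoate | C#C[C@H](OC(C)=O)/C=C/CCCC(=O)OC | intermediate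
8 | (Z)-non-3-en-1-ol | CCCCC/C=C\CCO | starting material
9 | (Z)-non-3-enoic acid | CCCCC/C=C\CC(O)=O | intermediate
10 | 1-[(Z)-non-3-enoyl]imidazole | CCCCC/C=C\CC(=O)n1ccnc1 | intermediate
11 | (Z)-N-methoxy-N-methylnon-3-enamide | CCCCC/C=C\CC(=O)N(C)OC | intermediate
12 | 1,1-dichloroethene | C=C(Cl)Cl | starting material
13 | 2,2-dichlorovinyllithium | [Li]C=C(Cl)Cl | intermediate
14 | (Z)-1,1-dichloroundeca-1,5-dien-3-one | CCCCC/C=C\CC(=O)C=C(Cl)Cl | intermediate
15 | methyl (5E,7R,10Z,14Z)-7-acetoxy-10-chloro-12-oxoicosa-5,10,14-trien-8-ynoate | CCCCC/C=C\CC(=O)/C=C(Cl)/C#C[C@H](OC(C)=O)/C=C/CCCC(=O)OC | intermediate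
16 | methyl (5E,10Z,14Z)-9-acetoxy-10-chloro-12-oxoicosa-5,7,8,10,14-pentaenoate, (aR) axis at C7=C8=C9 | CCCCC/C=C\CC(=O)/C=C(Cl)/C(OC(C)=O)=[C@@]=C([H])/C=C/CCCC(=O)OC | intermediate
17 | methyl (5E,10E,14Z)-9-acetoxy-10-chloro-12-oxoicosa-5,7,8,10,14-pentaenoate, (aR) axis at C7=C8=C9 | CCCCC/C=C\CC(=O)/C=C(Cl)\C(OC(C)=O)=[C@@]=C([H])/C=C/CCCC(=O)OC | intermediate
18 | methyl (5E,7Z,12R,14Z)-12-acetoxy-10-chloro-9-oxoprosta-5,7,10,14-tetraenoate | CCCCC/C=C\C[C@@]1(OC(C)=O)C=C(Cl)C(=O)/C1=C\C=C\CCCC(=O)OC | target

**Step count and risks**

Total steps: 8. Longest linear sequence: 5 steps (1 → 3 → 6 → 7 → 15 → 18, or 8 → 9 → 11 → 14 → 15 → 18).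

Steps most likely to fail:

Step 8 (most risk). The closure of an acyloxyallene onto a Lewis-acid-bound ketone is untested. It also needs the chloro-enone to reach the U-shape and the acetyl group to move from O9 to O12. The sense of rotation at C12 is a model, not a fact; if the product is clean but antipodal, the other enantiomeric series is reached by inverting the sense of the resolution in step 3 (acylation instead of methanolysis).
Fallback, setting out from 15 and coming back at 18: the ring closure is separated from the acetyl transfer and run as a protic, solvent-assisted rearrangement of the Piancatelli kind. 15 is rearranged with AgSbF6 as before and 16 is isolated by filtration through neutral alumina. Anhydrous HCl (1.5 equiv) in (CF3)2CHOH/CH2Cl2 at −40 → 0 °C then equilibrates 16 with 17, the hydrogen-bonded hydroxypentadienyl cation closes, and the acetyl group is given up to the medium. This gives methyl (5E,7Z,12R,14Z)-10-chloro-12-hydroxy-9-oxoprosta-5,7,10,14-tetraenoate F1, which Ac2O, DMAP and Et3N in CH2Cl2 convert into 18.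

Step 7. Which C–Cl bond of 14 couples first is argued by analogy. Double coupling, ionization of the allylic/propargylic acetate by zerovalent palladium, and base-induced conjugation of the β,γ-enone are further threats.
Fallback, setting out from 11 and coming back at 15: the geometry is fixed by an anti hydrochlorination and the coupling is steered to a C–I bond. 11 and ethynylmagnesium bromide 4 (THF, 0 °C) give (Z)-undec-5-en-1-yn-3-one F2. N-Iodosuccinimide with AgNO3 (10 mol%) in acetone gives (Z)-1-iodoundec-5-en-1-yn-3-one F3. LiCl in AcOH adds HCl across the alkyne in the anti sense to give (1E,5Z)-1-chloro-1-iodoundeca-1,5-dien-3-one F4, with chlorine cis and iodine trans to the acyl group. Sonogashira coupling of F4 with 7 (same catalyst, 0 °C) then touches only the C–I bond, with retention, and gives 15.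

Step 6. The carbenoid 13 survives only below about −90 °C, where the Weinreb amide is sluggish, and it may deprotonate the acidic C2 methylene of 11 instead.
Fallback, setting out from 11 and coming back at 14: trans-1,2-dichloroethene and MeLi (2 equiv, Et2O, 0 °C) give lithium chloroacetylide F5. This is acylated by 11 at −78 °C to (Z)-1-chloroundec-5-en-1-yn-3-one F6. LiCl in AcOH (conjugate addition of chloride to the chlorine-bearing alkyne carbon, then protonation) gives 14.

Further compounds
F1 | step 8 | methyl (5E,7Z,12R,14Z)-10-chloro-12-hydroxy-9-oxoprosta-5,7,10,14-tetraenoate | CCCCC/C=C\C[C@@]1(O)C=C(Cl)C(=O)/C1=C\C=C\CCCC(=O)OC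
F2 | step 7 | (Z)-undec-5-en-1-yn-3-one | CCCCC/C=C\CC(=O)C#C
F3 | step 7 | (Z)-1-iodoundec-5-en-1-yn-3-one | CCCCC/C=C\CC(=O)C#CI
F4 | step 7 | (1E,5Z)-1-chloro-1-iodoundeca-1,5-dien-3-one | CCCCC/C=C\CC(=O)/C=C(Cl)/I
F5 | step 6 | lithium chloroacetylide | [Li]C#CCl
F6 | step 6 | (Z)-1-chloroundec-5-en-1-yn-3-one | CCCCC/C=C\CC(=O)C#CCl
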